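**Retrosynthetic overview** (chromanone numbering; ring A = benzene ring, ring B = O1/C2–C4 ring, ring C = pyran-2-one)
1. Ring B is the hemiketal of a 2-hydroxyaryl 1,3-diketone. It is closed last, when three benzyl ethers are removed and the C8a phenol adds to the C2 carbonyl; (2R) is then taken by resolution.
2. C3–C4 is disconnected to the ring A aldehyde and the dianion of 6-acetonyl-4-benzyloxypyran-2-one (ring C from triacetic acid lactone); the aldol is followed by oxidation at C4.
3. The strategy rests on ring A: a resorcinol with the acyl carbon C4 on C4a, the 3-methylbutyl chain on C5 and oxygens on C7 and C8a. An ester-substituted vinylketene (Wolff shift of a vinyl diazo keto ester) and an ynol ether build it through C5–C4a, C7–C8, C4a–C8a and C6–C7, with the two oxygens differentiated.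
4. The ynol ether is ethoxyethyne: it is purchased, is polarised like a silyl ynol ether, and its ethyl ether ortho to the ester is later cleaved selectively by BCl3. The ester is ethyl because ethyl diazoacetate is the purchasable diazoacetate.
5. Ring order: C (purchased), A (step 3), B (step 12).

Key step: step 3

Assumption: C2 is a hemiketal carbon that equilibrates with the open hydroxyaryl diketone, so no step can fix it kinetically; the route makes the C2 racemate, takes the (2R)-enantiomer by resolution, and it should be kept as a cold solid.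

**Route**

Step 1
Reactants: 1 5-methylhexanal
Product: 2 5-methyl-2-methylidenehexanal
Conditions: 37% aq. HCHO (1.1 equiv), pyrrolidine (10 mol%), EtCO2H (10 mol%), iPrOH, 45 °C
Reagents that add atoms: formaldehyde, C=O
Why: Amine-catalysed Mannich condensation of the aldehyde with formaldehyde and β-elimination of the amine (organocatalytic α-methylenation) should give the 2-substituted acrolein, since only one α-position is present.

Step 2
Reactants: 2 5-methyl-2-methylidenehexanal; 3 ethyl diazoacetate
Product: 5 ethyl 2-diazo-7-methyl-4-methylidene-3-oxooctanoate, via diazo aldol adduct 4 (not isolated)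
Conditions: DBU (20 mol%), DMSO, rt; then IBX (1.5 equiv), rt
Reagents that add atoms: none
Why: DBU-catalysed aldol-type 1,2-addition of the diazoacetate carbanion to the aldehyde, then IBX oxidation of the allylic carbinol in the same flask, should give the vinyl diazo keto ester with the diazo group intact; the carbinol centre of 4 is destroyed.

Step 3
Reactants: 5 ethyl 2-diazo-7-methyl-4-methylidene-3-oxooctanoate; 6 ethoxyethyne
Product: 11 ethyl 2-ethoxy-4-hydroxy-6-(3-methylbutyl)benzoate, via vinylketene 7 (not isolated), via alkenylcyclobutenone 8 (not isolated), via dienylketene 9 (not isolated), via cyclohexadienone 10 (not isolated)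
Conditions: 6 (3 equiv), degassed ClCH2CH2Cl, hν (300 nm), rt, sealed quartz tube; then 80 °C
Reagents that add atoms: none
Why: Proposed new method: light expels N2 from 5 and the alkenyl group shifts from the ketone carbon to the carbene carbon (Wolff rearrangement, C5–C4a) to give ester-substituted vinylketene 7, whose carbonyl carbon is attacked by the nucleophilic CH terminus of 6 while the oxygen-bearing alkyne carbon bonds to the ketene α-carbon ([2+2], C7–C8 and C4a–C8a), giving cyclobutenone 8. On warming, 4π electrocyclic opening of the C7–C4a bond gives dienylketene 9, ring A closes by 6π electrocyclisation of C6 onto C7, and dienone 10 tautomerises to the C7 phenol. The closest known reaction is the photochemical Danheiser benzannulation of α-diazo enones with alkoxy- and siloxyalkynes; new here is the α-diazo β-keto ester as ketene source, which places the ester on C4a. No stereocentre is formed, and ester, chain and both oxygens take their ring positions from the connectivity of the two partners. The step needs [2+2] addition across the ketene C=C and not [4+2] through the ester carbonyl, and it needs the alkenyl group cis to the ketene in 9: the polarisation of the ynol ether fixes the orientation, an ester carbonyl is a weak heterodiene, and reversible opening of 8 should drain through the isomer that can cyclise.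

Step 4
Reactants: 11 ethyl 2-ethoxy-4-hydroxy-6-(3-methylbutyl)benzoate
Product: 12 ethyl 2,4-dihydroxy-6-(3-methylbutyl)benzoate
Conditions: BCl3 (3 equiv), CH2Cl2, −78 to 0 °C; aq. NaHCO3
Reagents that add atoms: none
Why: BCl3 chelates between the ester carbonyl and the ortho ether oxygen and chloride removes the ethyl group (chelation-controlled Lewis-acid ether cleavage), which should leave the ethyl ester untouched.

Step 5
Reactants: 12 ethyl 2,4-dihydroxy-6-(3-methylbutyl)benzoate
Product: 13 ethyl 2,4-bis(benzyloxy)-6-(3-methylbutyl)benzoate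
Conditions: BnBr (2.5 equiv), K2CO3 (3 equiv), DMF, 60 °C
Reagents that add atoms: benzyl bromide, BrCc1ccccc1
Why: Williamson ether synthesis should alkylate both phenoxides, the hydrogen-bonded ortho one on warming in DMF.

Step 6
Reactants: 13 ethyl 2,4-bis(benzyloxy)-6-(3-methylbutyl)benzoate
Product: 14 [2,4-bis(benzyloxy)-6-(3-methylbutyl)phenyl]methanol
Conditions: LiAlH4 (2 equiv), THF, 0 °C to reflux
Reagents that add atoms: none
Why: Hydride reduction of the ester; the small hydride should reach the 2,6-disubstituted ester that carbon nucleophiles would not, and benzyl ethers are inert.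

Step 7
Reactants: 14 [2,4-bis(benzyloxy)-6-(3-methylbutyl)phenyl]methanol
Product: 15 2,4-bis(benzyloxy)-6-(3-methylbutyl)benzaldehyde
Conditions: MnO2 (10 equiv), CH2Cl2, rt
Reagents that add atoms: none
Why: Benzylic alcohol oxidation by MnO2 should stop at the aldehyde, turning the hindered C4 carbon into an electrophile that enolates can attack.

Step 8
Reactants: 16 4-hydroxy-6-methyl-2H-pyran-2-one (triacetic acid lactone)
Product: 17 4-(benzyloxy)-6-methyl-2H-pyran-2-one
Conditions: BnOH (1.1 equiv), PPh3 (1.2 equiv), DIAD (1.2 equiv), THF, 0 °C to rt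
Reagents that add atoms: benzyl alcohol, OCc1ccccc1
Why: Mitsunobu alkylation of the acidic 4-hydroxyl should give the 4-O-benzyl ether and avoid the C3-alkylation that halide alkylation of this ambident anion can give.

Step 9
Reactants: 17 4-(benzyloxy)-6-methyl-2H-pyran-2-one
Product: 18 4-(benzyloxy)-6-(2-oxopropyl)-2H-pyran-2-one
Conditions: LiN(iPr)2 (1.1 equiv), THF, −78 °C; MeC(O)N(OMe)Me (1.2 equiv), −78 to −40 °C; aq. NH4Cl
Reagents that add atoms: N-methoxy-N-methylacetamide, CC(=O)N(C)OC
Why: The 6-methyl group is deprotonated as a vinylogous ester enolate and C-acylated by the Weinreb amide (vinylogous Claisen-type acylation); the chelated tetrahedral adduct should release the more acidic ketone only on work-up.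

Step 10
Reactants: 18 4-(benzyloxy)-6-(2-oxopropyl)-2H-pyran-2-one; 15 2,4-bis(benzyloxy)-6-(3-methylbutyl)benzaldehyde
Product: 19 4-(benzyloxy)-6-{4-[2,4-bis(benzyloxy)-6-(3-methylbutyl)phenyl]-4-hydroxy-2-oxobutyl}-2H-pyran-2-one (racemic)
Conditions: LiN(iPr)2 (2.2 equiv), THF, −78 to −30 °C; 15, −78 °C; AcOH, −78 °C
Reagents that add atoms: none
Why: Two equivalents of base should deprotonate first the CH2 between ring C and the ketone and then the methyl group, and the dianion should react at the last-formed terminal carbon (aldol addition of a β-dicarbonyl-type dianion) to form C3–C4; the carbinol centre is racemic and is removed in step 11.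

Step 11
Reactants: 19 4-(benzyloxy)-6-{4-[2,4-bis(benzyloxy)-6-(3-methylbutyl)phenyl]-4-hydroxy-2-oxobutyl}-2H-pyran-2-one
Product: 20 1-[2,4-bis(benzyloxy)-6-(3-methylbutyl)phenyl]-4-[4-(benzyloxy)-2-oxo-2H-pyran-6-yl]butane-1,3-dione
Conditions: Dess–Martin periodinane (1.1 equiv), CH2Cl2, 0 °C to rt
Reagents that add atoms: none
Why: Dess–Martin oxidation of the β-hydroxy ketone should give the 1,3-diketone, which enolises and resists further oxidation at controlled stoichiometry.

Step 12
Reactants: 20 1-[2,4-bis(benzyloxy)-6-(3-methylbutyl)phenyl]-4-[4-(benzyloxy)-2-oxo-2H-pyran-6-yl]butane-1,3-dione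
Product: 22 rac-2,7-dihydroxy-2-[(4-hydroxy-2-oxo-2H-pyran-6-yl)methyl]-5-(3-methylbutyl)-2,3-dihydro-4H-chromen-4-one, via open triol diketone 21 (not isolated)
Conditions: H2 (1 atm), 10% Pd/C, EtOAc, rt, stopped after uptake of 3 equiv
Reagents that add atoms: none
Why: Hydrogenolysis should remove the three O-benzyl groups faster than it reduces the pyranone or the hydrogen-bonded aryl ketone, and the freed C8a phenol should add to the C2 carbonyl (6-exo-trig hemiketalisation) to close ring B as the C2 racemate.

Step 13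
Reactants: 22 rac-2,7-dihydroxy-2-[(4-hydroxy-2-oxo-2H-pyran-6-yl)methyl]-5-(3-methylbutyl)-2,3-dihydro-4H-chromen-4-one
Product: 23 (2R)-2,7-dihydroxy-2-[(4-hydroxy-2-oxo-2H-pyran-6-yl)methyl]-5-(3-methylbutyl)-2,3-dihydro-4H-chromen-4-one
Conditions: preparative HPLC, amylose tris(3,5-dimethylphenylcarbamate) on silica, heptane/EtOH/HCO2H, 5 °C; (2R)-fraction evaporated cold; (2S)-fraction left in MeOH with Et3N (cat.) and re-injected
Reagents that add atoms: none
Why: Resolution on a chiral stationary phase should give the (2R)-enantiomer (to be assigned by ECD against calculation), and the (2S)-fraction should re-equilibrate to the racemate through the open diketone and can be recycled.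

**Compound list**
1 | 5-methylhexanal | CC(C)CCCC=O | starting material
2 | 5-methyl-2-methylidenehexanal | C=C(CCC(C)C)C=O | intermediate
3 | ethyl diazoacetate | CCOC(=O)C=[N+]=[N-] | starting material
4 | ethyl 2-diazo-3-hydroxy-7-methyl-4-methylideneoctanoate (racemic) | C=C(CCC(C)C)C(O)C(=[N+]=[N-])C(=O)OCC | intermediate
5 | ethyl 2-diazo-7-methyl-4-methylidene-3-oxooctanoate | C=C(CCC(C)C)C(=O)C(=[N+]=[N-])C(=O)OCC | intermediate
6 | ethoxyethyne | C#COCC | starting material
7 | ethyl 6-methyl-3-methylidene-2-(oxomethylidene)heptanoate | CCOC(=O)C(=C=O)C(=C)CCC(C)C | intermediate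
8 | ethyl 2-ethoxy-1-(5-methylhex-1-en-2-yl)-4-oxocyclobut-2-ene-1-carboxylate (racemic) | CCOC(=O)C1(C(=C)CCC(C)C)C(OCC)=CC1=O | intermediate
9 | ethyl (2Z)-3-ethoxy-2-(5-methylhex-1-en-2-yl)-5-oxopenta-2,4-dienoate | O=C=C/C(OCC)=C(\C(=C)CCC(C)C)C(=O)OCC | intermediate
10 | ethyl 6-ethoxy-2-(3-methylbutyl)-4-oxocyclohexa-1,5-diene-1-carboxylate | CCOC(=O)C1=C(CCC(C)C)CC(=O)C=C1OCC | intermediate
11 | ethyl 2-ethoxy-4-hydroxy-6-(3-methylbutyl)benzoate | CCOC(=O)c1c(CCC(C)C)cc(O)cc1OCC | intermediate
12 | ethyl 2,4-dihydroxy-6-(3-methylbutyl)benzoate | CCOC(=O)c1c(CCC(C)C)cc(O)cc1O | intermediate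
13 | ethyl 2,4-bis(benzyloxy)-6-(3-methylbutyl)benzoate | CCOC(=O)c1c(CCC(C)C)cc(OCc2ccccc2)cc1OCc1ccccc1 | intermediate
14 | [2,4-bis(benzyloxy)-6-(3-methylbutyl)phenyl]methanol | OCc1c(CCC(C)C)cc(OCc2ccccc2)cc1OCc1ccccc1 | intermediate
15 | 2,4-bis(benzyloxy)-6-(3-methylbutyl)benzaldehyde | O=Cc1c(CCC(C)C)cc(OCc2ccccc2)cc1OCc1ccccc1 | intermediate
16 | 4-hydroxy-6-methyl-2H-pyran-2-one | Cc1cc(O)cc(=O)o1 | starting material
17 | 4-(benzyloxy)-6-methyl-2H-pyran-2-one | Cc1cc(OCc2ccccc2)cc(=O)o1 | intermediate
18 | 4-(benzyloxy)-6-(2-oxopropyl)-2H-pyran-2-one | CC(=O)Cc1cc(OCc2ccccc2)cc(=O)o1 | intermediate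
19 | 4-(benzyloxy)-6-{4-[2,4-bis(benzyloxy)-6-(3-methylbutyl)phenyl]-4-hydroxy-2-oxobutyl}-2H-pyran-2-one (racemic) | CC(C)CCc1cc(OCc2ccccc2)cc(OCc2ccccc2)c1C(O)CC(=O)Cc1cc(OCc2ccccc2)cc(=O)o1 | intermediate
20 | 1-[2,4-bis(benzyloxy)-6-(3-methylbutyl)phenyl]-4-[4-(benzyloxy)-2-oxo-2H-pyran-6-yl]butane-1,3-dione | CC(C)CCc1cc(OCc2ccccc2)cc(OCc2ccccc2)c1C(=O)CC(=O)Cc1cc(OCc2ccccc2)cc(=O)o1 | intermediate
21 | 1-[2,4-dihydroxy-6-(3-methylbutyl)phenyl]-4-(4-hydroxy-2-oxo-2H-pyran-6-yl)butane-1,3-dione | CC(C)CCc1cc(O)cc(O)c1C(=O)CC(=O)Cc1cc(O)cc(=O)o1 | intermediate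
22 | rac-2,7-dihydroxy-2-[(4-hydroxy-2-oxo-2H-pyran-6-yl)methyl]-5-(3-methylbutyl)-2,3-dihydro-4H-chromen-4-one | CC(C)CCc1cc(O)cc2c1C(=O)CC(O)(Cc1cc(O)cc(=O)o1)O2 | intermediate
23 | (2R)-2,7-dihydroxy-2-[(4-hydroxy-2-oxo-2H-pyran-6-yl)methyl]-5-(3-methylbutyl)-2,3-dihydro-4H-chromen-4-one | CC(C)CCc1cc(O)cc2c1C(=O)C[C@@](O)(Cc1cc(O)cc(=O)o1)O2 | target

**Step count**
Total: 13 steps. Longest linear sequence: 11 steps (steps 1–7 and 10–13); steps 8–9 make the ring C fragment.

**Steps most likely to fail**

1. Step 3. The ester-substituted vinylketene may be captured by the ynol ether in a [4+2] sense through its ester carbonyl, or may dimerise, before the [2+2] addition. Ring opening of the cyclobutenone may also favour the rotamer that cannot close.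
Fallback, from 2 and 6, returning at 15: the acyl carbon C4 is added after ring A is made. MeMgBr should add to 2 to give 6-methyl-3-methylideneheptan-2-ol F1, and MnO2 should give 6-methyl-3-methylideneheptan-2-one F2. LiN(SiMe3)2 and CF3CO2CH2CF3 should give 1,1,1-trifluoro-8-methyl-5-methylidenenonane-2,4-dione F3, and MsN3/Et3N/H2O in MeCN should transfer the diazo group with loss of the trifluoroacetyl group to give 1-diazo-6-methyl-3-methylideneheptan-2-one F4. Irradiation of F4 with 6 and warming, the established form of the benzannulation with an α-diazo enone, should give 3-ethoxy-5-(3-methylbutyl)phenol F5. BBr3 should give 5-(3-methylbutyl)benzene-1,3-diol F6, and BnBr/K2CO3 should give 1,3-bis(benzyloxy)-5-(3-methylbutyl)benzene F7. Vilsmeier–Haack formylation (POCl3, DMF), which goes ortho to the chain and para to a benzyloxy group, should then give 15.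

2. Step 10. The second deprotonation may be incomplete, so that the monoanion reacts at the internal CH2, and the adduct of the electron-rich aldehyde may revert by retro-aldol cleavage or dehydrate.
Fallback, from 15 and 17, returning at 19: the chain is built with two monoanions. The lithium enolate of N-methoxy-N-methylacetamide (LiN(iPr)2, THF, −78 °C) should add to 15 to give 3-[2,4-bis(benzyloxy)-6-(3-methylbutyl)phenyl]-3-hydroxy-N-methoxy-N-methylpropanamide F8. TBSOTf/2,6-lutidine should give its tert-butyldimethylsilyl ether, 3-[2,4-bis(benzyloxy)-6-(3-methylbutyl)phenyl]-3-[(tert-butyldimethylsilyl)oxy]-N-methoxy-N-methylpropanamide F9. The 6-methyl anion of 17 (LiN(iPr)2, THF, −78 °C) should be acylated by F9 to give 4-(benzyloxy)-6-{4-[2,4-bis(benzyloxy)-6-(3-methylbutyl)phenyl]-4-[(tert-butyldimethylsilyl)oxy]-2-oxobutyl}-2H-pyran-2-one F10, and HF·pyridine in THF should free 19.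

3. Step 13. Ring-chain tautomerism during elution and evaporation may erode the enantiomeric purity of the collected fraction.
Fallback, from 22, returning at 23: the configuration is set in a crystal lattice. 22 is stirred as a slurry with one enantiomer of N,N-dimethyl-1-phenylethylamine (a tertiary amine, which cannot condense with the diketone) in iPrOH/EtOAc. The less soluble salt, N,N-dimethyl-1-phenylethanaminium 6-{[(2R)-2,7-dihydroxy-5-(3-methylbutyl)-4-oxo-3,4-dihydro-2H-chromen-2-yl]methyl}-2-oxo-2H-pyran-4-olate F11, should crystallise while the dissolved epimer equilibrates through the open diketone (crystallisation-induced diastereomer transformation). The amine is used as whichever enantiomer makes the salt of the (2R)-hemiketal the less soluble. Cold aq. KHSO4/EtOAc should then free 23.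

**Further compounds**
F1 | step 3 | 6-methyl-3-methylideneheptan-2-ol | CC(O)C(=C)CCC(C)C
F2 | step 3 | 6-methyl-3-methylideneheptan-2-one | CC(=O)C(=C)CCC(C)C
F3 | step 3 | 1,1,1-trifluoro-8-methyl-5-methylidenenonane-2,4-dione | O=C(CC(=O)C(=C)CCC(C)C)C(F)(F)F
F4 | step 3 | 1-diazo-6-methyl-3-methylideneheptan-2-one | [N-]=[N+]=CC(=O)C(=C)CCC(C)C
F5 | step 3 | 3-ethoxy-5-(3-methylbutyl)phenol | CCOc1cc(O)cc(CCC(C)C)c1
F6 | step 3 | 5-(3-methylbutyl)benzene-1,3-diol | CC(C)CCc1cc(O)cc(O)c1
F7 | step 3 | 1,3-bis(benzyloxy)-5-(3-methylbutyl)benzene | CC(C)CCc1cc(OCc2ccccc2)cc(OCc2ccccc2)c1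
F8 | step 10 | 3-[2,4-bis(benzyloxy)-6-(3-methylbutyl)phenyl]-3-hydroxy-N-methoxy-N-methylpropanamide | CC(C)CCc1cc(OCc2ccccc2)cc(OCc2ccccc2)c1C(O)CC(=O)N(C)OC
F9 | step 10 | 3-[2,4-bis(benzyloxy)-6-(3-methylbutyl)phenyl]-3-[(tert-butyldimethylsilyl)oxy]-N-methoxy-N-methylpropanamide | CC(C)CCc1cc(OCc2ccccc2)cc(OCc2ccccc2)c1C(O[Si](C)(C)C(C)(C)C)CC(=O)N(C)OC
F10 | step 10 | 4-(benzyloxy)-6-{4-[2,4-bis(benzyloxy)-6-(3-methylbutyl)phenyl]-4-[(tert-butyldimethylsilyl)oxy]-2-oxobutyl}-2H-pyran-2-one | CC(C)CCc1cc(OCc2ccccc2)cc(OCc2ccccc2)c1C(O[Si](C)(C)C(C)(C)C)CC(=O)Cc1cc(OCc2ccccc2)cc(=O)o1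
F11 | step 13 | N,N-dimethyl-1-phenylethanaminium 6-{[(2R)-2,7-dihydroxy-5-(3-methylbutyl)-4-oxo-3,4-dihydro-2H-chromen-2-yl]methyl}-2-oxo-2H-pyran-4-olate (cation drawn without its configuration) | CC(C)CCc1cc(O)cc2c1C(=O)C[C@@](O)(Cc1cc([O-])cc(=O)o1)O2.CC([NH+](C)C)c1ccccc1
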